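**Retrosynthetic overview**

1. Labdane numbering is used: ring A = C1–C5 and C10, ring B = C5–C10, C17 on C8, C20 on C10, side chain C11–C16. The last cuts are the ω-silyl ether and then C12–C13 (hydroboration/B-alkyl Suzuki–Miyaura coupling). The coupling joins a C9-vinyl bicyclic core to an (E)-3-iodobut-2-enyl ester that already carries the C30 chain, so the allylic alcohols at C15 and C17 never have to be told apart.
2. Ring B is not closed as a six-membered ring. It comes by one-carbon ring expansion of the five-membered ring C5–C7–C8–C9–C10 of a tricyclic spiro-epoxide (cyclopropane C5–C6–C7, oxirane C8–O–C17), triggered by one electron from Cp2TiCl.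
3. Enabling feature: in ring B the allylic alcohol HO–C17–C8=C7 lies homoallylic, through C6, to the ring-fusion methine C5–H, which sits between the quaternary carbons C4 and C10. This O–C17–C8=C7–C6–C5–H array is what a β-titanoxy cyclopropylcarbinyl radical leaves after it opens to a tertiary radical and takes up hydrogen.
4. The tricycle comes from a diazoketone by intramolecular cyclopropanation of the exocyclic C5=C6 olefin. The acid behind it comes from β-cyclogeranyl but-3-enoate by an enantioselective Ireland–Claisen rearrangement (C9–C10 bond, both stereocentres, C5=C6 unveiled). The C30 acid comes from two pentadecanolide halves.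
5. Ring order: ring A is bought (β-cyclocitral); the five- and three-membered rings close together; the oxirane is added; ring B appears last, by expansion.

Key step: step 7

Remark: the target is read as the 5R,9S,10R (ent-labdane) diene diol, esterified at O15 with 30-hydroxytriacontanoic acid (carbonyl carbon plus 29 CH2).

Assumption: the (S,S)-controller of step 3 is taken to give the (2S,1′S)-acid. The sense of induction cannot be derived with certainty for a tetrasubstituted olefin, and the equally available (R,R)-controller would be used if it proves opposite.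

**Route**

Step 1
Reactants: 1 β-cyclocitral (2,6,6-trimethylcyclohex-1-ene-1-carbaldehyde)
Product: 2 β-cyclogeraniol, (2,6,6-trimethylcyclohex-1-en-1-yl)methanol
Conditions: NaBH4, MeOH, 0 °C
Reagents that add atoms: none
Why: Borohydride 1,2-reduction of the hindered conjugated aldehyde should give the primary allylic alcohol and leave the tetrasubstituted olefin alone.

Step 2
Reactants: 2 β-cyclogeraniol; 3 but-3-enoic acid
Product: 4 (2,6,6-trimethylcyclohex-1-en-1-yl)methyl but-3-enoate
Conditions: DCC, DMAP (5 mol %), CH2Cl2, −10 → 0 °C
Reagents that add atoms: none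
Why: Steglich esterification at low temperature with little DMAP should acylate the primary allylic alcohol before the β,γ-unsaturated acid can slip into conjugation.

Step 3
Reactants: 4 (2,6,6-trimethylcyclohex-1-en-1-yl)methyl but-3-enoate
Product: 6 (2S)-2-[(1S)-1,3,3-trimethyl-2-methylidenecyclohexyl]but-3-enoic acid, via Z(O)-boron ketene acetal 5 (not isolated)
Conditions: (S,S)-bromoborane (1.2 equiv, from the (S,S)-stilbenediamine bis[3,5-bis(trifluoromethyl)benzenesulfonamide] and BBr3, CH2Cl2, then vacuum), iPr2NEt, CH2Cl2, −78 °C, then −20 → 4 °C; aq. work-up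
Reagents that add atoms: (S,S)-2-bromo-4,5-diphenyl-1,3-bis{[3,5-bis(trifluoromethyl)phenyl]sulfonyl}-1,3,2-diazaborolidine, BrB1N(S(=O)(=O)c2cc(cc(c2)C(F)(F)F)C(F)(F)F)[C@@H](c2ccccc2)[C@H](c2ccccc2)N1S(=O)(=O)c1cc(cc(c1)C(F)(F)F)C(F)(F)F (its boron unit stands in 5 only and is lost on work-up)
Why: In this enantioselective boron-enolate variant of the Ireland–Claisen rearrangement, soft enolisation with iPr2NEt in CH2Cl2 should give the Z(O)-ketene acetal (vinyl cis to O–B), whose chair transition state puts C11 and C1 equatorial and the C10 methyl axial and so sets the C9/C10 relative configuration, while the C2-symmetric sulfonamide ligand on boron selects the olefin face and thus the absolute configuration; the shift also forms C9–C10 and moves the ring olefin to the exocyclic C5=C6 position.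

Step 4
Reactants: 6 (2S)-2-[(1S)-1,3,3-trimethyl-2-methylidenecyclohexyl]but-3-enoic acid
Product: 8 (3S)-1-diazo-3-[(1S)-1,3,3-trimethyl-2-methylidenecyclohexyl]pent-4-en-2-one, via acid chloride 7 (not isolated)
Conditions: Me2C=C(Cl)NMe2, CH2Cl2, 0 °C → rt; then CH2N2 (excess), Et2O, 0 °C
Reagents that add atoms: 1-chloro-N,N,2-trimethylprop-1-en-1-amine, CC(C)=C(Cl)N(C)C (chlorine of 7 only); diazomethane, C=[N+]=[N-]
Why: Neutral acid chloride formation with an α-chloroenamine, followed by acylation of excess diazomethane (first stage of the Arndt–Eistert sequence), should give the α-diazoketone without acid or amine base, so that the doubly activated C9–H and the acid-sensitive C5=C6 olefin stay untouched.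

Step 5
Reactants: 8 (3S)-1-diazo-3-[(1S)-1,3,3-trimethyl-2-methylidenecyclohexyl]pent-4-en-2-one
Product: 9 tricyclic cyclopropyl ketone (5S,7R,9S,10S): cyclopentanone C5–C7–C8(=O)–C9–C10 cis-fused to ring A at C5–C10 and to the cyclopropane C5–C6–C7, with C6, the C10 methyl and the C9 vinyl on the same face of the five-membered ring
Conditions: Rh2(OAc)4 (1 mol %), CH2Cl2, rt, slow addition of 8
Reagents that add atoms: none
Why: In this intramolecular carbenoid cyclopropanation of a γ,δ-unsaturated α-diazoketone the three-atom tether holds the electrophilic rhodium carbenoid at C7 over the face of C5=C6 that is syn to C9, so the five- and three-membered rings should close together as one cis-fused diastereomer, faster than attack on the β,γ-vinyl group, which could only give a bicyclo[2.1.0]pentanone; the new centres C5 and C7 are erased in step 7.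

Step 6
Reactants: 9 tricyclic cyclopropyl ketone
Product: 11 spiro-epoxide (5S,7R,8R,9S,10S) with oxirane C8–O–C17, via lithium chlorohydrin alkoxide 10 (not isolated)
Conditions: ICH2Cl, MeLi·LiBr, THF–Et2O, −78 °C → rt
Reagents that add atoms: chloroiodomethane, ClCI (CH2 of 11, CH2Cl of 10); methyllithium, [Li]C (lithium of 10 only)
Why: In this halomethyllithium epoxidation, chloromethyllithium made by iodine–lithium exchange in the presence of the ketone is small and should add at −78 °C faster than it enolises C9, from the face anti to the cyclopropane methylene and the vinyl group, and the alkoxide closes the oxirane on warming; the C8 centre so set is erased in step 7.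

Step 7
Reactants: 11 spiro-epoxide
Product: 12 [(1S,4aR,8aR)-1-ethenyl-5,5,8a-trimethyl-1,4,4a,5,6,7,8,8a-octahydronaphthalen-2-yl]methanol (5R,9S,10R; C9 vinyl, C7=C8, C17 OH)
Conditions: Cp2TiCl2 (20 mol %), Mn dust, 2,4,6-collidine·HCl, 1,4-cyclohexadiene, THF, rt, slow addition of 11
Reagents that add atoms: none
Why: Proposed new method: Cp2TiCl (trivalent titanium, made in the flask) gives one electron to the oxirane and opens the C8–O bond to the tertiary β-titanoxy radical at C8, a cyclopropylcarbinyl radical; scission of the C5–C7 bond shared by the three- and five-membered rings gives C7=C8 and the tertiary C5 radical, so that the five-membered ring C5–C7–C8–C9–C10 becomes ring B with C6 as the inserted atom, after which 1,4-cyclohexadiene delivers hydrogen to C5 and collidinium chloride frees the C17 alcohol and returns Cp2TiCl2. The closest known reaction types are the reductive titanocene opening of epoxides with a hydrogen-atom donor, the titanocene-induced fragmentation of the strained ring next to the spiro-oxirane of pinane oxides (which gives 1-hydroxymethylcyclohexenes), and the opening of thujane-type bicyclo[3.1.0]hex-2-yl radicals and cations to p-menthene six-membered rings; new is their union for an endocyclic cleavage with reductive end. No ring is closed by bond formation: ring B arises only by cleavage of the zero-atom bridge of the bicyclo[3.1.0]hexane, and the cyclopropane and the oxirane vanish. The only new stereocentre, C5, is under substrate control, since the donor should reach the planar radical from the face opposite the axial C10 methyl and the axial C4 methyl, which gives the trans ring fusion, while C9 and C10 are untouched and C7 and C8 become sp2. The selectivity needed is cleavage of C5–C7 and not C6–C7, and it is secured by the tertiary versus primary radical, by relief of the three contiguous quaternary carbons C4–C5–C10, and by the fact that the primary radical of the wrong cleavage is a 2,2-disubstituted but-3-enyl radical that should reclose faster than the slow donor traps it, so that the system drains to the C5 radical. The buffered neutral medium should keep the acid-labile epoxide from ionising and leave the vinyl group alone.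

Step 8
Reactants: 13 ω-pentadecalactone (oxacyclohexadecan-2-one)
Product: 14 15-bromopentadecanoic acid
Conditions: HBr (33 % in AcOH), cat. H2SO4, 60 °C
Reagents that add atoms: hydrogen bromide, Br
Why: Acid-mediated alkyl–oxygen cleavage of the macrolactone by bromide (SN2 at the primary carbinol carbon) should give the ω-bromo acid.

Step 9
Reactants: 14 15-bromopentadecanoic acid
Product: 15 15-bromopentadecan-1-ol
Conditions: BH3·THF, THF, 0 °C → rt; MeOH quench
Reagents that add atoms: none
Why: Chemoselective borane reduction of the carboxylic acid should leave the primary alkyl bromide untouched.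

Step 10
Reactants: 15 15-bromopentadecan-1-ol
Product: 16 [(15-bromopentadecyl)oxy](tert-butyl)dimethylsilane
Conditions: TBSCl, imidazole, CH2Cl2, rt
Reagents that add atoms: tert-butyldimethylsilyl chloride, CC(C)(C)[Si](C)(C)Cl
Why: Imidazole-promoted silylation of the primary alcohol gives an ether that withstands Grignard formation.

Step 11
Reactants: 16 [(15-bromopentadecyl)oxy](tert-butyl)dimethylsilane; 14 15-bromopentadecanoic acid
Product: 19 30-[(tert-butyldimethylsilyl)oxy]triacontanoic acid, via Grignard reagent 17 (not isolated), via chloromagnesium carboxylate 18 (not isolated)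
Conditions: 16: Mg, THF, 40 °C; 14: MeMgCl (1 equiv), THF, −20 °C; combine, Li2CuCl4 (3 mol %), NMP, −20 °C → rt; aq. NH4Cl
Reagents that add atoms: magnesium, [Mg] (in 17 only); methylmagnesium chloride, C[Mg]Cl (MgCl of 18 only)
Why: Copper-catalysed cross-coupling of a primary alkyl Grignard reagent with a primary alkyl bromide, run on the pre-formed halomagnesium carboxylate so that the acid function is inert, should join the two C15 halves to the C30 chain.

Step 12
Reactants: 20 but-2-yn-1-ol
Product: 22 (E)-3-iodobut-2-en-1-ol, via alkenylzirconocene 21 (not isolated)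
Conditions: Cp2Zr(H)Cl (2.2 equiv), THF, rt; then I2, 0 °C
Reagents that add atoms: zirconocene chloride hydride, [H][Zr](Cl)(C1C=CC=C1)C1C=CC=C1 (in 21 only); iodine, II
Why: In this hydrozirconation–iodination the Zr–H bond adds syn, excess reagent should let zirconium settle on the methyl-bearing carbon remote from the zirconium alkoxide, and iodinolysis with retention then fixes the geometry needed for the C13=C14 olefin.

Step 13
Reactants: 22 (E)-3-iodobut-2-en-1-ol; 19 30-[(tert-butyldimethylsilyl)oxy]triacontanoic acid
Product: 23 (E)-3-iodobut-2-en-1-yl 30-[(tert-butyldimethylsilyl)oxy]triacontanoate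
Conditions: DCC, DMAP (cat.), CH2Cl2, rt
Reagents that add atoms: none
Why: Steglich esterification of an unhindered primary allylic alcohol should leave the vinyl iodide and the silyl ether untouched.

Step 14
Reactants: 12 C9-vinyl bicyclic allylic alcohol; 23 (E)-3-iodobut-2-en-1-yl 30-[(tert-butyldimethylsilyl)oxy]triacontanoate
Product: 25 (5R,9S,10R)-17-hydroxylabda-7,13E-dien-15-yl 30-[(tert-butyldimethylsilyl)oxy]triacontanoate, via B-alkyl-9-BBN adduct 24 (not isolated)
Conditions: 9-BBN-H (2.2 equiv), THF, 0 °C → rt; then 23, PdCl2(dppf) (5 mol %), AsPh3, Cs2CO3, DMF–H2O, rt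
Reagents that add atoms: 9-borabicyclo[3.3.1]nonane, [H]B1C2CCCC1CCC2 (its boron units stand in 24 only)
Why: In this one-flask hydroboration and B-alkyl Suzuki–Miyaura coupling, 9-BBN-H should add only to the monosubstituted C11=C12 olefin with boron on C12 (a further equivalent is held by the C17 hydroxyl as a borinate that the aqueous base cleaves again), and zerovalent palladium should insert into the C–I bond far faster than it ionises the primary allylic alkanoate, so that C12–C13 forms with retention of the E geometry and the C15 ester arrives in place.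

Step 15
Reactants: 25 silyl-protected ester
Product: 26 target, (5R,9S,10R)-17-hydroxylabda-7,13E-dien-15-yl 30-hydroxytriacontanoate
Conditions: HF·pyridine, THF–pyridine, 0 °C → rt
Reagents that add atoms: none
Why: Buffered fluoride-mediated desilylation should free the primary ω-alcohol without acyl migration, ester cleavage or allylic ionisation.

**Compound list**

1 | β-cyclocitral | CC1=C(C=O)C(C)(C)CCC1 | starting material
2 | β-cyclogeraniol | CC1=C(CO)C(C)(C)CCC1 | intermediate
3 | but-3-enoic acid | C=CCC(=O)O | starting material
4 | (2,6,6-trimethylcyclohex-1-en-1-yl)methyl but-3-enoate | C=CCC(=O)OCC1=C(C)CCCC1(C)C | intermediate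
5 | Z(O)-boron ketene acetal of 4 with the (S,S)-diazaborolidine | C=C/C=C(\OB1N(S(=O)(=O)c2cc(cc(c2)C(F)(F)F)C(F)(F)F)[C@@H](c2ccccc2)[C@H](c2ccccc2)N1S(=O)(=O)c1cc(cc(c1)C(F)(F)F)C(F)(F)F)OCC1=C(C)CCCC1(C)C | intermediate
6 | (2S)-2-[(1S)-1,3,3-trimethyl-2-methylidenecyclohexyl]but-3-enoic acid | C=C[C@H](C(=O)O)[C@]1(C)CCCC(C)(C)C1=C | intermediate
7 | acid chloride of 6 | C=C[C@H](C(=O)Cl)[C@]1(C)CCCC(C)(C)C1=C | intermediate
8 | (3S)-1-diazo-3-[(1S)-1,3,3-trimethyl-2-methylidenecyclohexyl]pent-4-en-2-one | C=C[C@H](C(=O)C=[N+]=[N-])[C@]1(C)CCCC(C)(C)C1=C | intermediate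
9 | tricyclic cyclopropyl ketone (5S,7R,9S,10S) | O=C1[C@@H](C=C)[C@]2(C)CCCC(C)(C)[C@@]23C[C@@H]13 | intermediate
10 | lithium alkoxide of the C8 chlorohydrin | [Li+].[O-][C@@]1(CCl)[C@@H](C=C)[C@]2(C)CCCC(C)(C)[C@@]23C[C@@H]13 | intermediate
11 | spiro-epoxide (5S,7R,8R,9S,10S) | C1O[C@]12[C@@H](C=C)[C@]3(C)CCCC(C)(C)[C@@]34C[C@@H]24 | intermediate
12 | [(1S,4aR,8aR)-1-ethenyl-5,5,8a-trimethyl-1,4,4a,5,6,7,8,8a-octahydronaphthalen-2-yl]methanol | C=C[C@@H]1C(CO)=CC[C@@H]2C(C)(C)CCC[C@@]12C | intermediate
13 | ω-pentadecalactone | O=C1CCCCCCCCCCCCCCO1 | starting material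
14 | 15-bromopentadecanoic acid | OC(=O)CCCCCCCCCCCCCCBr | intermediate
15 | 15-bromopentadecan-1-ol | OCCCCCCCCCCCCCCCBr | intermediate
16 | [(15-bromopentadecyl)oxy](tert-butyl)dimethylsilane | CC(C)(C)[Si](C)(C)OCCCCCCCCCCCCCCCBr | intermediate
17 | 15-[(tert-butyldimethylsilyl)oxy]pentadecylmagnesium bromide | CC(C)(C)[Si](C)(C)OCCCCCCCCCCCCCCC[Mg]Br | intermediate
18 | chloromagnesium 15-bromopentadecanoate | BrCCCCCCCCCCCCCCC(=O)O[Mg]Cl | intermediate
19 | 30-[(tert-butyldimethylsilyl)oxy]triacontanoic acid | OC(=O)CCCCCCCCCCCCCCCCCCCCCCCCCCCCCO[Si](C)(C)C(C)(C)C | intermediate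
20 | but-2-yn-1-ol | CC#CCO | starting material
21 | (E)-alkenylzirconocene, zirconium alkoxide | C/C(=C\CO[Zr](Cl)(C1C=CC=C1)C1C=CC=C1)[Zr](Cl)(C1C=CC=C1)C1C=CC=C1 | intermediate
22 | (E)-3-iodobut-2-en-1-ol | C/C(I)=C\CO | intermediate
23 | (E)-3-iodobut-2-en-1-yl 30-[(tert-butyldimethylsilyl)oxy]triacontanoate | C/C(I)=C\COC(=O)CCCCCCCCCCCCCCCCCCCCCCCCCCCCCO[Si](C)(C)C(C)(C)C | intermediate
24 | B-alkyl-9-BBN adduct of 12 (C12–B, C17–O–B) | C1CC2CCCC(C1)B2CC[C@@H]1C(COB2C3CCCC2CCC3)=CC[C@@H]2C(C)(C)CCC[C@@]12C | intermediate
25 | (5R,9S,10R)-17-hydroxylabda-7,13E-dien-15-yl 30-[(tert-butyldimethylsilyl)oxy]triacontanoate | C/C(=C\COC(=O)CCCCCCCCCCCCCCCCCCCCCCCCCCCCCO[Si](C)(C)C(C)(C)C)CC[C@@H]1C(CO)=CC[C@@H]2C(C)(C)CCC[C@@]12C | intermediate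
26 | (5R,9S,10R)-17-hydroxylabda-7,13E-dien-15-yl 30-hydroxytriacontanoate | C/C(=C\COC(=O)CCCCCCCCCCCCCCCCCCCCCCCCCCCCCO)CC[C@@H]1C(CO)=CC[C@@H]2C(C)(C)CCC[C@@]12C | target

**Counts and risks**

Total step count: 15. Longest linear sequence: 9 steps (steps 1–7, 14 and 15).

First risk, step 7.
- What may go wrong: hydrogen may be transferred to the primary radical of the exocyclic C6–C7 cleavage before it recloses. Lewis-acidic titanium or manganese salts may open the cyclopropylcarbinyl epoxide ionically. The C5 radical may lose hydrogen by disproportionation. Hydrogen may be delivered to the wrong face of C5.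
- Fallback: it sets out from 11 and comes back at 12. It reaches the same C8 radical by an established tin hydride chain, free of metal salts and with a donor concentration that a syringe pump can keep very low.
- The oxirane is opened at C17 with caesium benzoate (DMF, 80 °C) to the tertiary alcohol/primary benzoate F1.
- F1 is acylated with methyl chlorooxoacetate and DMAP to the mixed methyl oxalate F2.
- Bu3SnH and AIBN in refluxing toluene (deoxygenation of a tertiary alkyl oxalate) then give, after cyclopropylcarbinyl opening and hydrogen transfer, the ring-expanded benzoate F3.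
- K2CO3 in MeOH converts F3 into 12.

Second risk, step 3.
- What may go wrong: the bulky boron ketene acetal may rearrange too slowly at the tetrasubstituted olefin. The enolate geometry may erode. Part of the flux may leak through a boat transition state. The facial discrimination may be insufficient.
- Fallback: it sets out from 4 and comes back at 6. It gives up reagent control for a racemic rearrangement and a classical resolution.
- LDA in THF–DMPU and TMSCl at −78 °C give the (Z)-silyl ketene acetal F4, which rearranges on warming to the racemic trimethylsilyl ester F5.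
- Hydrolysis gives the racemic acid, that is 6 together with its enantiomer F6.
- Crystallisation with 1-phenylethylamine (the enantiomer giving the less soluble salt with 6, to be found by trial) gives the diastereomerically pure ammonium salt F7, and acidification returns 6.

Third risk, step 6.
- What may go wrong: C9 may be enolised, with epimerisation or migration of the vinyl double bond into conjugation. Addition to the hindered carbonyl group may be slow.
- Fallback: it sets out from 9 and comes back at 12. It replaces carbenoid addition by olefination and epoxidation.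
- Non-basic Petasis methylenation (Cp2TiMe2, toluene, 70 °C) gives the methylidene diene F8.
- Dimethyldioxirane (acetone, −20 °C) should oxidise the more nucleophilic, cyclopropyl-conjugated 1,1-disubstituted olefin in preference to the monosubstituted vinyl group. Oxygen is delivered from the face anti to the cyclopropane methylene, which gives the C8-epimeric spiro-epoxide F9.
- Under the conditions of step 7, F9 gives the same C8 radical and hence 12.

**Further compounds**

F1 | step 7 | C8 tertiary alcohol, C17 benzoate from 11 | O[C@@]1(COC(=O)c2ccccc2)[C@@H](C=C)[C@]2(C)CCCC(C)(C)[C@@]23C[C@@H]13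
F2 | step 7 | C8 methyl oxalate of F1 | COC(=O)C(=O)O[C@@]1(COC(=O)c2ccccc2)[C@@H](C=C)[C@]2(C)CCCC(C)(C)[C@@]23C[C@@H]13
F3 | step 7 | C17 benzoate of 12 | C=C[C@@H]1C(COC(=O)c2ccccc2)=CC[C@@H]2C(C)(C)CCC[C@@]12C
F4 | step 3 | (Z)-trimethylsilyl ketene acetal of 4 | C=C/C=C(\O[Si](C)(C)C)OCC1=C(C)CCCC1(C)C
F5 | step 3 | trimethylsilyl ester of the acid (racemic, one enantiomer drawn) | C=C[C@H](C(=O)O[Si](C)(C)C)[C@]1(C)CCCC(C)(C)C1=C
F6 | step 3 | (2R)-2-[(1R)-1,3,3-trimethyl-2-methylidenecyclohexyl]but-3-enoic acid | C=C[C@@H](C(=O)O)[C@@]1(C)CCCC(C)(C)C1=C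
F7 | step 3 | 1-phenylethylammonium salt of 6 (cation drawn without its configuration) | C=C[C@H](C(=O)[O-])[C@]1(C)CCCC(C)(C)C1=C.CC([NH3+])c1ccccc1
F8 | step 6 | C8 methylidene diene from 9 | C=C1[C@@H](C=C)[C@]2(C)CCCC(C)(C)[C@@]23C[C@@H]13
F9 | step 6 | C8 epimer of spiro-epoxide 11 | C1O[C@@]12[C@@H](C=C)[C@]3(C)CCCC(C)(C)[C@@]34C[C@@H]24
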